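Ring C is cut at C3–C4 and O1–C2. The cut exploits two features. C4 (on C4a) and O1 (on C8a) hang from adjacent carbons of ring A, which is the pattern of a salicylaldehyde. The C2–C3 pair, with C3 carrying ring B, is the triple bond of 4-methoxyphenylacetylene with its free end capped by a silyl group. One rhodium-catalysed oxidative annulation cleaves the formyl C–H bond, takes up the alkyne and closes the pyranone, forming both bonds at once. Its precursor is the fully decorated salicylaldehyde (3-OMe, 4-O-prenyl). It is reached in two steps by formylating symmetric 2-methoxyresorcinol and then alkylating only the non-chelated hydroxyl. Buffered fluoride finally exchanges silicon for H-2.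

Key step: step 3

Remark: isoflavone numbering is used (ring A = benzo ring C4a–C8a, ring B = 4-methoxyphenyl on C3, ring C = pyranone O1–C2–C3–C4–C4a–C8a). The target has no stereocentre and no stereogenic double bond, so no configuration has to be set.

Step 1
Reactants: 1 2-methoxyresorcinol; 2 N,N-dimethylformamide
Product: 4 2,4-dihydroxy-3-methoxybenzaldehyde, via iminium chloride 3 (not isolated)
Conditions: POCl3, DMF, MeCN, −15 °C to rt; then H2O, 50 °C
Reagents that add atoms: N,N-dimethylformamide (2), CN(C)C=O; water, O
Why: Vilsmeier–Haack formylation: the preformed chloroiminium salt attacks the carbon of 1 that is ortho to one hydroxyl and para to the other (C4 and C6 are equivalent by symmetry, C5 is meta to both), the iminium group of 3 shuts the ring down against a second attack, and warm water hydrolyses 3 to 4; doing this before the etherification turns the later choice between two hydroxyls from a statistical into a chelation-controlled one.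

Step 2
Reactants: 4 2,4-dihydroxy-3-methoxybenzaldehyde; 5 prenyl bromide (1-bromo-3-methylbut-2-ene)
Product: 6 2-hydroxy-3-methoxy-4-(3-methylbut-2-enyloxy)benzaldehyde
Conditions: 5 (1.05 equiv), CsHCO3, MeCN, 60 °C
Reagents that add atoms: prenyl bromide (5), CC(C)=CCBr
Why: Williamson ether synthesis under chelation control: the 2-OH is locked in a hydrogen bond to the formyl oxygen and is the weaker acid, so the mild base ionises only the 4-OH (para to CHO), whose phenoxide displaces bromide from 5 in an SN2 reaction, while the formyl group lowers the nucleophilicity of the ring enough to suppress C-prenylation.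

Step 3
Reactants: 6 2-hydroxy-3-methoxy-4-(3-methylbut-2-enyloxy)benzaldehyde; 7 4-[(trimethylsilyl)ethynyl]anisole
Product: 8 8,4'-dimethoxy-7-(3-methylbut-2-enyloxy)-2-(trimethylsilyl)isoflavone
Conditions: [Cp*RhCl2]2 (2.5 mol%), anhydrous Cu(OAc)2 (2.2 equiv), 7 (1.5 equiv), 4 Å molecular sieves, o-xylene, 100 °C, N2
Reagents that add atoms: none
Why: Proposed new method: acetate exchange gives Cp*Rh(OAc)2, the phenoxide of 6 binds trivalent rhodium, acetate-assisted metalation cleaves the formyl C–H bond to a five-membered acyl rhodacycle (Rh, O1, C8a, C4a, C4), and 7 inserts into the Rh–acyl bond, which forms C3–C4 and gives a seven-membered rhodacycle. Ring C is then closed by C–O reductive elimination from this metallacycle (O1–C2), overall a formal [4+2] annulation of the four-atom unit O1–C8a–C4a–C4 with the two-carbon unit C2–C3, and two equivalents of Cu(OAc)2 return monovalent rhodium to the trivalent state. The closest known reaction type is the rhodium/copper oxidative annulation of salicylaldehydes with diaryl, dialkyl and aryl alkyl alkynes to 2,3-disubstituted chromones; new here is the aryl silyl alkyne, whose orientation is inferred from Larock-type heteroannulations, in which silicon ends up on the carbon next to the heteroatom. The selectivity needed is regiochemical, acyl carbon to the aryl-bearing alkyne carbon, and three effects in 7 point the same way: the short new C–C bond avoids the bulky SiMe3 group, silicon stabilises the C–Rh bond on its own carbon, and the partial positive charge on the other carbon is stabilised by the 4-methoxyphenyl group and by the β-silicon effect. Chemoselectivity rests on chelation, which holds only the formyl C–H next to rhodium, while the trisubstituted prenyl alkene is a poor insertion partner, 100 °C lies far below the Claisen rearrangement of aryl prenyl ethers, and the absence of silver salts, water and polar solvent shields the alkynyl C–Si bond. No stereocentre is formed, and any material that loses silicon in the flask is carried on together with 8, since step 4 brings both to 9.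

Step 4
Reactants: 8 8,4'-dimethoxy-7-(3-methylbut-2-enyloxy)-2-(trimethylsilyl)isoflavone
Product: 9 8,4'-dimethoxy-7-(3-methylbut-2-enyloxy)isoflavone (target)
Conditions: Bu4NF, AcOH, THF, 0 °C to rt
Reagents that add atoms: none
Why: Fluoride-induced protodesilylation of a C(sp2)–Si bond: fluoride forms a pentacoordinate silicate, the departing C2 carbanion equivalent (C2–H is the most acidic position of a chromone) is protonated by acetic acid, and the buffer keeps the medium free of hydroxide that would add to C2 and open ring C, while the prenyl and methyl ethers are inert.

Compound list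
1 | 2-methoxyresorcinol (2-methoxybenzene-1,3-diol) | COc1c(O)cccc1O | starting material
2 | N,N-dimethylformamide | CN(C)C=O | starting material
3 | (2,4-dihydroxy-3-methoxybenzylidene)dimethyliminium chloride | C[N+](C)=Cc1ccc(O)c(OC)c1O.[Cl-] | intermediate
4 | 2,4-dihydroxy-3-methoxybenzaldehyde | O=Cc1ccc(O)c(OC)c1O | intermediate
5 | prenyl bromide (1-bromo-3-methylbut-2-ene) | CC(C)=CCBr | starting material
6 | 2-hydroxy-3-methoxy-4-(3-methylbut-2-enyloxy)benzaldehyde | O=Cc1ccc(OCC=C(C)C)c(OC)c1O | intermediate
7 | 4-[(trimethylsilyl)ethynyl]anisole | COc1ccc(C#C[Si](C)(C)C)cc1 | starting material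
8 | 8,4'-dimethoxy-7-(3-methylbut-2-enyloxy)-2-(trimethylsilyl)isoflavone | COc1ccc(-c2c([Si](C)(C)C)oc3c(OC)c(OCC=C(C)C)ccc3c2=O)cc1 | intermediate
9 | 8,4'-dimethoxy-7-(3-methylbut-2-enyloxy)isoflavone | COc1ccc(-c2coc3c(OC)c(OCC=C(C)C)ccc3c2=O)cc1 | target

Total step count: 4
Longest linear sequence: 4 steps (1 → 4 → 6 → 8 → 9)

Steps most likely to fail

**1. Step 3 (Proposed new method).**
- Risk: the alkyne may insert in the reverse sense. The acyl rhodium species may lose CO before insertion. The alkynyl C–Si bond may be cleaved early, followed by copper-mediated oxidative dimerisation of the alkyne.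
- Fallback: the known deoxybenzoin construction of ring C, which sets out from 1 and comes back at 9.
  - Friedel–Crafts acylation of 1 with 4-methoxyphenylacetic acid in BF3·OEt2 at 85 °C should give 1-(2,4-dihydroxy-3-methoxyphenyl)-2-(4-methoxyphenyl)ethanone F1. Attack occurs at the same carbon that is formylated in step 1.
  - Vilsmeier-type C-formylation of the active methylene with 2, BF3·OEt2 and MeSO2Cl at 70 °C, followed by cyclodehydration, should close ring C to 7-hydroxy-8,4'-dimethoxyisoflavone F2.
  - Williamson etherification of the single remaining hydroxyl with 5 and K2CO3 in acetone at reflux returns to 9.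

**2. Step 4.**
- Risk: a nucleophile may add to C2 and open ring C, or the Si–C cleavage may stall in the buffered medium.
- Fallback: ring opening becomes the intended path. It sets out from 8 and comes back at 9.
  - NaOH in aqueous EtOH at reflux should strip silicon and excise C2 by ring opening and retro-Claisen cleavage. This is the classical alkaline degradation of isoflavones, and it should give 1-[2-hydroxy-3-methoxy-4-(3-methylbut-2-enyloxy)phenyl]-2-(4-methoxyphenyl)ethanone F3.
  - Condensation of F3 with N,N-dimethylformamide dimethyl acetal in toluene at 100 °C puts C2 back as a CH unit. It closes ring C onto the chelated phenol to give 9.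

**3. Step 2.**
- Risk: site selectivity may be lost through alkylation of the chelated hydroxyl as well, or prenylation may compete at carbon.
- Fallback: the order of events is reversed. It sets out from 1 and comes back at 6.
  - Mono-etherification of 1 (used in excess and recovered) with 5 and K2CO3 in DMF at rt should give 2-methoxy-3-(3-methylbut-2-enyloxy)phenol F4.
  - Casnati–Skattebøl ortho-formylation (MgCl2, Et3N, paraformaldehyde, MeCN, reflux) then places the aldehyde on the one free carbon next to the one remaining phenol. This gives 6 without any choice between two hydroxyls.

Further compounds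
F1 | step 3 | 1-(2,4-dihydroxy-3-methoxyphenyl)-2-(4-methoxyphenyl)ethanone | COc1ccc(CC(=O)c2ccc(O)c(OC)c2O)cc1
F2 | step 3 | 7-hydroxy-8,4'-dimethoxyisoflavone | COc1ccc(-c2coc3c(OC)c(O)ccc3c2=O)cc1
F3 | step 4 | 1-[2-hydroxy-3-methoxy-4-(3-methylbut-2-enyloxy)phenyl]-2-(4-methoxyphenyl)ethanone | COc1ccc(CC(=O)c2ccc(OCC=C(C)C)c(OC)c2O)cc1
F4 | step 2 | 2-methoxy-3-(3-methylbut-2-enyloxy)phenol | COc1c(O)cccc1OCC=C(C)C
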